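**Retrosynthetic overview**
1. The target is reached by selective C13 acetylation, after a fluoride-triggered desilylation that closes the butenolide (C6–O onto the C12 ester), from the C8 tiglate of a ten-membered seco-ester carbinol.
2. The ten-membered ring is closed by forming C7–C8: Ni/Cr-mediated (Nozaki–Hiyama–Kishi) addition of a C7 alkenyl bromide to the C8 aldehyde, an umpolung union of two electrophilic carbons (enoate β-carbon and formyl carbon).
3. Enabling feature: the fully substituted C7=C11 alkene of the future butenolide (C7–Br cis to C13H2OSi, C6 cis to the C12 ester) serves as a latent β-acylvinyl anion. The lactone ring O–C12–C11=C7–C6 is kept open (C6–OTES, ethyl ester), and the cis-fused C4–C5 oxirane ring acts as a turn element.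
4. The cyclisation precursor comes from a cis-epoxy aldehyde and the magnesium carbenoid of a 3,3-dibromoacrylate (C6–C7 bond). The epoxy aldehyde comes from neryl acetate: ozonolytic C–C cleavage, anti-crotylboration (C1/C10), hydroboration (C8), asymmetric epoxidation (C4/C5).
5. Ring order: oxirane (step 6), then ten-membered carbocycle (step 13), then butenolide (step 15).

Key step: step 13

Assumption: positions are called by germacrane numbering (ring C1–C10; C1 carbinol, C4/C5 epoxide, C6 lactone oxygen, C7=C11, C8 tiglate, C12 carbonyl, C13 CH2OAc); the epoxide of the target is cis-fused (C3 and C6 on the same side), so a Z-alkene of the nerol series is its precursor; the crotylborane of step 2 is a stock reagent made beforehand.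

**Step 1**
Reactants: 1 neryl acetate, (2Z)-3,7-dimethylocta-2,6-dien-1-yl acetate
Product: 3 (2Z)-3-methyl-6-oxohex-2-en-1-yl acetate, via secondary ozonide 2 (not isolated)
Conditions: O3 (1.0 equiv), CH2Cl2, −78 °C; then Me2S, −78 °C to rt
Reagents that add atoms: ozone, [O-][O+]=O
Why: Chemoselective ozonolysis with reductive work-up; the remote trialkyl alkene is more electron-rich than the alkene deactivated by the allylic acetoxy group and should be cleaved first, leaving the Z-alkene that later becomes the cis-epoxide.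

**Step 2**
Reactants: 3 (2Z)-3-methyl-6-oxohex-2-en-1-yl acetate
Product: 5 (2Z,6S,7R)-6-hydroxy-3,7-dimethylnona-2,8-dien-1-yl acetate, via diisopinocampheylborinate 4 (not isolated)
Conditions: (E)-crotyl-B(Ipc)2 [Ipc from (−)-α-pinene], THF/Et2O, −78 °C; then HOCH2CH2NH2, 0 °C to rt
Reagents that add atoms: (E)-crotyldiisopinocampheylborane, C/C=C/CB([C@H]1C[C@H]2C[C@@H]([C@@H]1C)C2(C)C)[C@H]1C[C@H]2C[C@@H]([C@@H]1C)C2(C)C
Why: Brown crotylboration through a closed chair transition state; the E-crotyl geometry gives the anti C1/C10 relationship and the isopinocampheyl groups direct attack to the re face of the aldehyde (1S,10R in target numbering).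

**Step 3**
Reactants: 5 (2Z,6S,7R)-6-hydroxy-3,7-dimethylnona-2,8-dien-1-yl acetate
Product: 7 (2Z,6S,7R)-6,9-dihydroxy-3,7-dimethylnon-2-en-1-yl acetate, via bis-borylated intermediate 6 (not isolated)
Conditions: 9-BBN (2.5 equiv), THF, 0 °C to rt; then H2O2, aq NaOAc, 0 °C
Reagents that add atoms: hydrogen peroxide, OO
Why: Anti-Markovnikov hydroboration–oxidation; 9-BBN should select the monosubstituted alkene over the trisubstituted Z-alkene, and the buffered oxidation spares the acetate (no new stereocentre).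

**Step 4**
Reactants: 7 (2Z,6S,7R)-6,9-dihydroxy-3,7-dimethylnon-2-en-1-yl acetate
Product: 8 (2Z,6S,7R)-3,7-dimethyl-6,9-bis(triethylsilyloxy)non-2-en-1-yl acetate
Conditions: TESCl (2.4 equiv), imidazole, DMF, 0 °C
Reagents that add atoms: chlorotriethylsilane, CC[Si](Cl)(CC)CC
Why: Standard silylation of both hydroxyls; the primary TES ether is the latent C8 aldehyde and the secondary one protects C1 to the end.

**Step 5**
Reactants: 8 (2Z,6S,7R)-3,7-dimethyl-6,9-bis(triethylsilyloxy)non-2-en-1-yl acetate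
Product: 9 (2Z,6S,7R)-3,7-dimethyl-6,9-bis(triethylsilyloxy)non-2-en-1-ol
Conditions: K2CO3 (0.2 equiv), MeOH, 0 °C
Reagents that add atoms: none
Why: Base-catalysed transesterification removes the acetate under conditions that TES ethers tolerate.

**Step 6**
Reactants: 9 (2Z,6S,7R)-3,7-dimethyl-6,9-bis(triethylsilyloxy)non-2-en-1-ol
Product: 10 {(2S,3R)-3-methyl-3-[(3S,4R)-4-methyl-3,6-bis(triethylsilyloxy)hexyl]oxiran-2-yl}methanol
Conditions: Ti(Oi-Pr)4 (0.2 equiv), L-(+)-diethyl tartrate (0.24 equiv), t-BuOOH, 4 Å MS, CH2Cl2, −20 °C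
Reagents that add atoms: tert-butyl hydroperoxide, CC(C)(C)OO
Why: Sharpless asymmetric epoxidation; L-(+)-tartrate delivers oxygen to the face that gives the (2S,3R)-epoxy alcohol of a nerol-type Z-allylic alcohol, and syn addition to the Z-alkene gives the cis-epoxide (4R,5S in target numbering).

**Step 7**
Reactants: 10 {(2S,3R)-3-methyl-3-[(3S,4R)-4-methyl-3,6-bis(triethylsilyloxy)hexyl]oxiran-2-yl}methanol
Product: 11 (2R,3R)-3-methyl-3-[(3S,4R)-4-methyl-3,6-bis(triethylsilyloxy)hexyl]oxirane-2-carbaldehyde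
Conditions: n-Pr4N[RuO4] (5 mol %), N-methylmorpholine N-oxide, 4 Å MS, CH2Cl2, rt
Reagents that add atoms: none
Why: Ley–Griffith oxidation of the primary epoxy alcohol under neutral conditions, so the epoxide and both TES ethers should survive.

**Step 8**
Reactants: 12 ethyl 2-(hydroxymethyl)acrylate
Product: 13 ethyl 2-({[tert-butyl(dimethyl)silyl]oxy}methyl)prop-2-enoate
Conditions: TBSCl, imidazole, CH2Cl2, rt
Reagents that add atoms: tert-butylchlorodimethylsilane, CC(C)(C)[Si](C)(C)Cl
Why: Standard silylation; the TBS ether is a poor leaving group and masks C13–OH until the end.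

**Step 9**
Reactants: 13 ethyl 2-({[tert-butyl(dimethyl)silyl]oxy}methyl)prop-2-enoate
Product: 15 ethyl 3-{[tert-butyl(dimethyl)silyl]oxy}-2-oxopropanoate, via trioxolane 14 (not isolated)
Conditions: O3, CH2Cl2, −78 °C; then Me2S, −78 °C to rt
Reagents that add atoms: ozone, [O-][O+]=O
Why: Ozonolysis of the 1,1-disubstituted acrylate alkene gives the α-keto ester and formaldehyde.

**Step 10**
Reactants: 15 ethyl 3-{[tert-butyl(dimethyl)silyl]oxy}-2-oxopropanoate
Product: 16 ethyl 3,3-dibromo-2-({[tert-butyl(dimethyl)silyl]oxy}methyl)prop-2-enoate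
Conditions: CBr4 (2 equiv), PPh3 (4 equiv), CH2Cl2, 0 °C
Reagents that add atoms: carbon tetrabromide, BrC(Br)(Br)Br
Why: Ramirez dibromo-olefination (Wittig reaction of Ph3P=CBr2) of the activated α-keto ester carbonyl.

**Step 11**
Reactants: 16 ethyl 3,3-dibromo-2-({[tert-butyl(dimethyl)silyl]oxy}methyl)prop-2-enoate; 11 (2R,3R)-3-methyl-3-[(3S,4R)-4-methyl-3,6-bis(triethylsilyloxy)hexyl]oxirane-2-carbaldehyde
Product: 19 ethyl (2E,4R)-3-bromo-2-({[tert-butyl(dimethyl)silyl]oxy}methyl)-4-{(2S,3R)-3-methyl-3-[(3S,4R)-4-methyl-3,6-bis(triethylsilyloxy)hexyl]oxiran-2-yl}-4-(triethylsilyloxy)but-2-enoate, via magnesium carbenoid 17 (not isolated), via magnesium alkoxide 18 (not isolated)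
Conditions: 16 (1.3 equiv), i-PrMgCl (1.3 equiv), THF, −78 °C; then 11, −78 °C; then TESOTf, 2,6-lutidine, −78 °C
Reagents that add atoms: triethylsilyl trifluoromethanesulfonate, CC[Si](CC)(CC)OS(=O)(=O)C(F)(F)F
Why: Chelation-directed bromine–magnesium exchange cis to the ester gives a configurationally defined alkenylmagnesium carbenoid, which should add to the cis-epoxy aldehyde under Felkin–Anh/Cornforth control (anti to the epoxide C–O, away from C4) to set C6 (6S in target numbering, 4R in 19 because of Br); the alkoxide is silylated cold before it can close onto the cis ester.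

**Step 12**
Reactants: 19 (the tris-TES bromoenoate of step 11)
Product: 21 ethyl (2E,4R)-3-bromo-2-({[tert-butyl(dimethyl)silyl]oxy}methyl)-4-{(2S,3R)-3-methyl-3-[(3S,4R)-4-methyl-6-oxo-3-(triethylsilyloxy)hexyl]oxiran-2-yl}-4-(triethylsilyloxy)but-2-enoate, via alkoxysulfonium chloride 20 (not isolated)
Conditions: (COCl)2, DMSO, CH2Cl2, −78 to −30 °C; then Et3N, −78 to 0 °C
Reagents that add atoms: none
Why: Swern oxidation converts a primary triethylsilyl ether directly into the aldehyde, while the secondary TES ethers and the primary TBS ether should stay.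

**Step 13**
Reactants: 21 (the bromoenoate aldehyde of step 12)
Product: 23 ten-membered seco-ester carbinol: ethyl 3-(TBS-oxy)-2-(cyclodecylidene)propanoate whose ring carries 8-OH, 1-OTES, 6-OTES, 10-CH3 and the cis 4,5-epoxide (4-CH3), ester cis to C6, all stereocentres as in 27, via alkenylchromium species 22 (not isolated)
Conditions: CrCl2 (8 equiv), NiCl2 (0.2 equiv), DMSO/THF (3:1), slow addition to 3 mM, rt
Reagents that add atoms: none
Why: Divalent chromium reduces NiCl2 to zerovalent nickel, which inserts into the C7–Br bond of the electron-poor bromoenoate, and transmetalation to trivalent chromium gives alkenylchromium 22, which adds to the C8 aldehyde, so that two carbons that are both electrophilic in 21 (enoate β-carbon and formyl carbon) are joined by polarity reversal. The closest known reaction type is the intramolecular Nozaki–Hiyama–Kishi alkenyl halide–aldehyde coupling used to close nine- to eleven-membered rings. The ten-membered carbocycle closes in the 10-exo-trig mode at high dilution, helped by the cis-fused oxirane at C4–C5, which folds the C3–C6 segment like a Z-alkene. The new C8 centre should be controlled by 1,3-allylic strain on the fully substituted C7=C11 alkene: C6–H and the forming C8–H eclipse the double bond (toward the ester and toward C13H2OTBS), the tether then spans C5 and C9 over one face, and the chromium-bound oxygen is placed on the face of the C6 silyloxy group, which is 8S. The step needs chemoselectivity for the aldehyde (alkenylchromium does not attack the ester or the epoxide), retention of the alkene geometry (a C7-bound chromium cannot isomerise through an allenolate) and freedom from β-elimination, which is why C6 carries a silyl ether and the lactone ring O–C12–C11=C7–C6 is left open, since in the closed butenolide the C6–O carboxylate would lie antiperiplanar to the C7–Cr bond.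

**Step 14**
Reactants: 23 (the seco-ester carbinol of step 13)
Product: 24 8-O-tiglate of 23, the (2E)-2-methylbut-2-enoate ester at C8
Conditions: tigloyl chloride (3 equiv), pyridine, DMAP (0.2 equiv), CH2Cl2, 0 °C to rt
Reagents that add atoms: tigloyl chloride, C/C=C(\C)C(Cl)=O
Why: DMAP-catalysed acylation of the only free hydroxyl; the thermodynamically stable E acid chloride should not isomerise, and no base-sensitive butenolide is present yet.

**Step 15**
Reactants: 24 (the tiglate of step 14)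
Product: 26 13-O-deacetyl target: the 6,12-butenolide with free C1–OH and C13–OH and the C8 tiglate, via seco hydroxy ester 25 (not isolated)
Conditions: n-Bu4NF (4 equiv), AcOH (4 equiv), THF, 0 °C to rt
Reagents that add atoms: none
Why: Buffered fluoride desilylation removes both TES ethers and the TBS ether; the freed C6 hydroxyl is held cis to the ethyl ester by the tetrasubstituted alkene and should lactonise spontaneously (5-exo-trig) to the butenolide.

**Step 16**
Reactants: 26 (the diol lactone of step 15)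
Product: 27 target, (1S,4R,5S,6S,8S,10R)-13-acetoxy-4,5-epoxy-1-hydroxy-8-tigloyloxygermacr-7(11)-en-12,6-olide
Conditions: AcCl (1.1 equiv), 2,4,6-collidine, CH2Cl2, −78 °C
Reagents that add atoms: acetyl chloride, CC(Cl)=O
Why: Kinetically selective acetylation of the unhindered primary allylic C13 hydroxyl over the hindered secondary C1 hydroxyl with a weak, hindered base that spares butenolide and epoxide.

**Compound list**
1 | neryl acetate, (2Z)-3,7-dimethylocta-2,6-dien-1-yl acetate | CC(C)=CCC/C(C)=C\COC(C)=O | starting material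
2 | secondary ozonide, (2Z)-5-(5,5-dimethyl-1,2,4-trioxolan-3-yl)-3-methylpent-2-en-1-yl acetate | CC1(C)OOC(CC/C(C)=C\COC(C)=O)O1 | intermediate (not isolated)
3 | (2Z)-3-methyl-6-oxohex-2-en-1-yl acetate | O=CCC/C(C)=C\COC(C)=O | intermediate
4 | diisopinocampheylborinate of 5 | C=C[C@@H](C)[C@@H](OB([C@H]1C[C@H]2C[C@@H]([C@@H]1C)C2(C)C)[C@H]1C[C@H]2C[C@@H]([C@@H]1C)C2(C)C)CC/C(C)=C\COC(C)=O | intermediate (not isolated)
5 | (2Z,6S,7R)-6-hydroxy-3,7-dimethylnona-2,8-dien-1-yl acetate | C=C[C@@H](C)[C@@H](O)CC/C(C)=C\COC(C)=O | intermediate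
6 | bis-borylated intermediate, 9-(9-BBN-yl) and 6-O-(9-BBN-yl) derivative of 7 | B1(CC[C@@H](C)[C@@H](OB2C3CCCC2CCC3)CC/C(C)=C\COC(C)=O)C2CCCC1CCC2 | intermediate (not isolated)
7 | (2Z,6S,7R)-6,9-dihydroxy-3,7-dimethylnon-2-en-1-yl acetate | OCC[C@@H](C)[C@@H](O)CC/C(C)=C\COC(C)=O | intermediate
8 | (2Z,6S,7R)-3,7-dimethyl-6,9-bis(triethylsilyloxy)non-2-en-1-yl acetate | CC[Si](CC)(CC)OCC[C@@H](C)[C@@H](O[Si](CC)(CC)CC)CC/C(C)=C\COC(C)=O | intermediate
9 | (2Z,6S,7R)-3,7-dimethyl-6,9-bis(triethylsilyloxy)non-2-en-1-ol | CC[Si](CC)(CC)OCC[C@@H](C)[C@@H](O[Si](CC)(CC)CC)CC/C(C)=C\CO | intermediate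
10 | {(2S,3R)-3-methyl-3-[(3S,4R)-4-methyl-3,6-bis(triethylsilyloxy)hexyl]oxiran-2-yl}methanol | CC[Si](CC)(CC)OCC[C@@H](C)[C@@H](O[Si](CC)(CC)CC)CC[C@@]1(C)O[C@H]1CO | intermediate
11 | (2R,3R)-3-methyl-3-[(3S,4R)-4-methyl-3,6-bis(triethylsilyloxy)hexyl]oxirane-2-carbaldehyde | CC[Si](CC)(CC)OCC[C@@H](C)[C@@H](O[Si](CC)(CC)CC)CC[C@@]1(C)O[C@H]1C=O | intermediate
12 | ethyl 2-(hydroxymethyl)acrylate | C=C(CO)C(=O)OCC | starting material
13 | ethyl 2-({[tert-butyl(dimethyl)silyl]oxy}methyl)prop-2-enoate | C=C(CO[Si](C)(C)C(C)(C)C)C(=O)OCC | intermediate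
14 | trioxolane, ethyl 3-({[tert-butyl(dimethyl)silyl]oxy}methyl)-1,2,4-trioxolane-3-carboxylate | CCOC(=O)C1(CO[Si](C)(C)C(C)(C)C)OCOO1 | intermediate (not isolated)
15 | ethyl 3-{[tert-butyl(dimethyl)silyl]oxy}-2-oxopropanoate | CCOC(=O)C(=O)CO[Si](C)(C)C(C)(C)C | intermediate
16 | ethyl 3,3-dibromo-2-({[tert-butyl(dimethyl)silyl]oxy}methyl)prop-2-enoate | CCOC(=O)C(CO[Si](C)(C)C(C)(C)C)=C(Br)Br | intermediate
17 | magnesium carbenoid, ethyl (2E)-3-bromo-3-(chloromagnesio)-2-(TBS-oxymethyl)prop-2-enoate (Mg cis to the ester) | CCOC(=O)/C(CO[Si](C)(C)C(C)(C)C)=C(/Br)[Mg]Cl | intermediate (not isolated)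
18 | magnesium alkoxide, chloromagnesium salt of the C6 carbinol corresponding to 19 | CC[Si](CC)(CC)OCC[C@@H](C)[C@@H](O[Si](CC)(CC)CC)CC[C@@]1(C)O[C@H]1[C@@H](O[Mg]Cl)/C(Br)=C(/CO[Si](C)(C)C(C)(C)C)C(=O)OCC | intermediate (not isolated)
19 | ethyl (2E,4R)-3-bromo-2-({[tert-butyl(dimethyl)silyl]oxy}methyl)-4-{(2S,3R)-3-methyl-3-[(3S,4R)-4-methyl-3,6-bis(triethylsilyloxy)hexyl]oxiran-2-yl}-4-(triethylsilyloxy)but-2-enoate | CC[Si](CC)(CC)OCC[C@@H](C)[C@@H](O[Si](CC)(CC)CC)CC[C@@]1(C)O[C@H]1[C@@H](O[Si](CC)(CC)CC)/C(Br)=C(/CO[Si](C)(C)C(C)(C)C)C(=O)OCC | intermediate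
20 | alkoxysulfonium chloride, dimethylsulfonium ether of the primary C8 oxygen of 19 | C[S+](C)OCC[C@@H](C)[C@@H](O[Si](CC)(CC)CC)CC[C@@]1(C)O[C@H]1[C@@H](O[Si](CC)(CC)CC)/C(Br)=C(/CO[Si](C)(C)C(C)(C)C)C(=O)OCC.[Cl-] | intermediate (not isolated)
21 | ethyl (2E,4R)-3-bromo-2-({[tert-butyl(dimethyl)silyl]oxy}methyl)-4-{(2S,3R)-3-methyl-3-[(3S,4R)-4-methyl-6-oxo-3-(triethylsilyloxy)hexyl]oxiran-2-yl}-4-(triethylsilyloxy)but-2-enoate | O=CC[C@@H](C)[C@@H](O[Si](CC)(CC)CC)CC[C@@]1(C)O[C@H]1[C@@H](O[Si](CC)(CC)CC)/C(Br)=C(/CO[Si](C)(C)C(C)(C)C)C(=O)OCC | intermediate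
22 | alkenylchromium species, 21 with CrCl2 in place of Br at C7 | O=CC[C@@H](C)[C@@H](O[Si](CC)(CC)CC)CC[C@@]1(C)O[C@H]1[C@@H](O[Si](CC)(CC)CC)/C([Cr](Cl)Cl)=C(/CO[Si](C)(C)C(C)(C)C)C(=O)OCC | intermediate (not isolated)
23 | ten-membered seco-ester carbinol (8-OH, 1-OTES, 6-OTES, cis 4,5-epoxide, exocyclic C7=C11 with CO2Et cis to C6 and CH2OTBS cis to C8; stereocentres as in 27) | O[C@H]1C[C@@H](C)[C@@H](O[Si](CC)(CC)CC)CC[C@@]2(C)O[C@H]2[C@@H](O[Si](CC)(CC)CC)/C1=C(/CO[Si](C)(C)C(C)(C)C)C(=O)OCC | intermediate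
24 | 8-O-tiglate of 23 | C/C=C(\C)C(=O)O[C@H]1C[C@@H](C)[C@@H](O[Si](CC)(CC)CC)CC[C@@]2(C)O[C@H]2[C@@H](O[Si](CC)(CC)CC)/C1=C(/CO[Si](C)(C)C(C)(C)C)C(=O)OCC | intermediate
25 | seco hydroxy ester, fully desilylated 24 (1,6,13-triol ethyl ester) | C/C=C(\C)C(=O)O[C@H]1C[C@@H](C)[C@@H](O)CC[C@@]2(C)O[C@H]2[C@@H](O)/C1=C(/CO)C(=O)OCC | intermediate (not isolated)
26 | 13-O-deacetyl target (1,13-diol, 6,12-butenolide, 8-tiglate) | C/C=C(\C)C(=O)O[C@H]1C[C@@H](C)[C@@H](O)CC[C@@]2(C)O[C@H]2[C@H]2OC(=O)C(CO)=C12 | intermediate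
27 | target, (1S,4R,5S,6S,8S,10R)-13-acetoxy-4,5-epoxy-1-hydroxy-8-tigloyloxygermacr-7(11)-en-12,6-olide | C/C=C(\C)C(=O)O[C@H]1C[C@@H](C)[C@@H](O)CC[C@@]2(C)O[C@H]2[C@H]2OC(=O)C(COC(C)=O)=C12 | target

**Totals and risks**
Total step count: 16. Longest linear sequence: 13 steps (steps 1–7 and 11–16, from neryl acetate).

Steps most likely to fail:

1. Step 13. Ring closure may lose out to intermolecular coupling or to reduction of the C7–Br bond, and the facial bias at C8 in the ten-membered transition state may be small. Fallback: setting out from 21, the cyclisation is run as in step 13 without regard to the outcome at C8. The mixture of 23 and the C8 epimer of 23 F1 is oxidised with Dess–Martin periodinane (NaHCO3, CH2Cl2) to the macrocyclic enone F2. This is reduced with (R)-2-methyl-CBS-oxazaborolidine and catecholborane at −78 °C, where hydride delivery is under reagent control (alkenyl carbon C7 as the large, C9H2 as the small substituent). This returns 23, where the main route continues.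

2. Step 11. The magnesium alkoxide may close onto the cis ester faster than it is silylated, and Felkin control at C6 may erode at the temperature needed for addition. Fallback: setting out from 11 (with carbenoid 17 made as in step 11), the addition mixture is warmed to 0 °C so that alkoxide 18 lactonises completely, giving the bromobutenolide F3, at which stage C6 epimers are separated. Swern oxidation of its primary TES ether gives the butenolide aldehyde F4. CrCl2/NiCl2 in DMSO/THF at 0 °C (to limit opening of the lactone) gives the macrocyclic butenolide carbinol F5. Tigloyl chloride/pyridine gives the butenolide tiglate F6. n-Bu4NF/AcOH removes both silyl groups and the route is rejoined at 26.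

3. Step 15. Under fluoride the freed hydroxyls may take part in acyl migration (tiglate from O8 to O6 or O13), or the new butenolide may be deprotonated at C6 with opening of the neighbouring epoxide. Fallback: setting out from 24, the two secondary TES ethers are cleaved by acid-catalysed ethanolysis (PPTS, EtOH, 0 °C), the C6 hydroxyl closing onto the ester under the same acid catalysis to give the 13-O-TBS lactone F7. The remaining primary TBS ether is then removed with Et3N·3HF in MeCN to give 26.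

**Further compounds**
F1 | step 13 | C8 epimer of 23 | O[C@@H]1C[C@@H](C)[C@@H](O[Si](CC)(CC)CC)CC[C@@]2(C)O[C@H]2[C@@H](O[Si](CC)(CC)CC)/C1=C(/CO[Si](C)(C)C(C)(C)C)C(=O)OCC
F2 | step 13 | macrocyclic enone (C8 ketone of 23) | O=C1C[C@@H](C)[C@@H](O[Si](CC)(CC)CC)CC[C@@]2(C)O[C@H]2[C@@H](O[Si](CC)(CC)CC)/C1=C(/CO[Si](C)(C)C(C)(C)C)C(=O)OCC
F3 | step 11 | bromobutenolide, (5R)-4-bromo-3-(TBS-oxymethyl)-5-{(2S,3R)-3-methyl-3-[(3S,4R)-4-methyl-3,6-bis(triethylsilyloxy)hexyl]oxiran-2-yl}furan-2(5H)-one | CC[Si](CC)(CC)OCC[C@@H](C)[C@@H](O[Si](CC)(CC)CC)CC[C@@]1(C)O[C@H]1[C@H]1OC(=O)C(CO[Si](C)(C)C(C)(C)C)=C1Br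
F4 | step 11 | butenolide aldehyde (C8 aldehyde of F3) | O=CC[C@@H](C)[C@@H](O[Si](CC)(CC)CC)CC[C@@]1(C)O[C@H]1[C@H]1OC(=O)C(CO[Si](C)(C)C(C)(C)C)=C1Br
F5 | step 11 | macrocyclic butenolide carbinol (8-OH, 1-OTES, 13-OTBS) | O[C@H]1C[C@@H](C)[C@@H](O[Si](CC)(CC)CC)CC[C@@]2(C)O[C@H]2[C@H]2OC(=O)C(CO[Si](C)(C)C(C)(C)C)=C12
F6 | step 11 | butenolide tiglate (8-O-tiglate of F5) | C/C=C(\C)C(=O)O[C@H]1C[C@@H](C)[C@@H](O[Si](CC)(CC)CC)CC[C@@]2(C)O[C@H]2[C@H]2OC(=O)C(CO[Si](C)(C)C(C)(C)C)=C12
F7 | step 15 | 13-O-TBS lactone (1-OH free, 8-tiglate) | C/C=C(\C)C(=O)O[C@H]1C[C@@H](C)[C@@H](O)CC[C@@]2(C)O[C@H]2[C@H]2OC(=O)C(CO[Si](C)(C)C(C)(C)C)=C12
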